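## Retrosynthetic overview

1. Notation: unit 1 is the 2-(3,4-dihydroxyphenyl)chroman-4-one (benzo ring A, pyranone ring C, aryl ring B); unit 2 is the 2-(4-hydroxyphenyl)chroman-4-one (benzo ring D, pyranone ring F, aryl ring E); C3 of unit 1 is bonded to C8 of unit 2. Target 26 ⇐ 25 ⇐ 23: the end only unmasks oxygen (six benzyl ethers; the ring-E hydroxyl is carried as a C–B bond).
2. Key disconnection: ring F is cut at O1–C2 and C4–C4a, giving phenol 14 (unit 1 carrying ring D as a 2-hydroxy-4,6-bis(benzyloxy)phenyl group on C3) and the (S)-β-lactone 20. Enabling feature: in unit 2, O1 and C4 sit on neighbouring carbons (C8a, C4a) of the phloroglucinol-type ring D, C4a has oxygen on both ortho carbons and on the para carbon, and C2 (benzylic, O-bearing) and C4 (acyl) are 1,3-related, which is the pattern of a 4-aryl-oxetan-2-one.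
3. 14 ⇐ 12 ⇐ 11 + 5: the C3(unit 1)–C8(unit 2) bond comes from an aryllead coupling at the β-keto ester carbon; the ester is then lost and C3 settles trans to C2.
4. 11 ⇐ 10 ⇐ 8 + 9: ring C is closed by a catalytic asymmetric oxa-Michael addition that sets C2 of unit 1.
5. Order of ring formation: rings A, B, D and E are bought as benzene rings; ring C is closed first (step 7), ring F last (step 14).

Key step: step 14

Remark: the sense of induction of the cinchona thiourea (step 7) is left to a calibration run. That of (R)-BINAP (step 10) is taken by analogy with the parent benzoylacetate series; if the other antipode forms, (S)-BINAP is used instead.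

## Route

Step 1
Reactants: 1 3,5-bis(benzyloxy)phenol
Product: 2 1,3-bis(benzyloxy)-5-(methoxymethoxy)benzene
Conditions: MOMCl, i-Pr2NEt, CH2Cl2, 0 °C to rt
Reagents that add atoms: chloromethyl methyl ether, COCCl
Why: O-alkylation of the phenol gives the methoxymethyl ether, which is the only acid-labile protecting group of the route and the directing group for step 2.

Step 2
Reactants: 2 1,3-bis(benzyloxy)-5-(methoxymethoxy)benzene
Product: 4 tributyl[2,4-bis(benzyloxy)-6-(methoxymethoxy)phenyl]stannane, via aryllithium 3 (not isolated)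
Conditions: n-BuLi, THF, 0 °C; then Bu3SnCl, −78 °C to rt
Reagents that add atoms: tributyltin chloride, CCCC[Sn](Cl)(CCCC)CCCC
Why: Directed ortho-metalation: the methoxymethoxy group, helped by the neighbouring benzyloxy group, directs lithiation to the carbon between them (two equivalent sites), and the aryllithium is trapped on tin.

Step 3
Reactants: 4 tributyl[2,4-bis(benzyloxy)-6-(methoxymethoxy)phenyl]stannane
Product: 5 [2,4-bis(benzyloxy)-6-(methoxymethoxy)phenyl]lead triacetate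
Conditions: Pb(OAc)4, Hg(OAc)2 (5 mol%), CHCl3, rt to 40 °C
Reagents that add atoms: lead tetraacetate, CC(=O)O[Pb](OC(C)=O)(OC(C)=O)OC(C)=O
Why: Tin-to-lead exchange (electrophilic ipso-substitution of the aryl–tin bond, with mercury diacetate as transmetalation catalyst) gives the aryllead triacetate without touching the acetal or the benzyl ethers.

Step 4
Reactants: 6 1-(2,4,6-trihydroxyphenyl)ethanone
Product: 7 1-[2,4-bis(benzyloxy)-6-hydroxyphenyl]ethanone
Conditions: BnBr (2.1 equiv), K2CO3 (2.1 equiv), DMF, rt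
Reagents that add atoms: benzyl bromide, BrCc1ccccc1
Why: Williamson etherification stops at the dibenzyl ether because the hydroxyl that is hydrogen-bonded to the ketone is the least nucleophilic.

Step 5
Reactants: 7 1-[2,4-bis(benzyloxy)-6-hydroxyphenyl]ethanone
Product: 8 tert-butyl 3-[2,4-bis(benzyloxy)-6-hydroxyphenyl]-3-oxopropanoate
Conditions: LiN(SiMe3)2 (3.1 equiv), THF, −78 °C; Boc2O (1.05 equiv), −78 to 0 °C; 1 M HCl work-up
Reagents that add atoms: di-tert-butyl dicarbonate, CC(C)(C)OC(=O)OC(=O)OC(C)(C)C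
Why: Claisen-type C-carboxylation of the ketone enolate within the phenoxide–enolate dianion, in which the chelated phenoxide is the poorer nucleophile.

Step 6
Reactants: 8 tert-butyl 3-[2,4-bis(benzyloxy)-6-hydroxyphenyl]-3-oxopropanoate; 9 3,4-bis(benzyloxy)benzaldehyde
Product: 10 tert-butyl 2-[2,4-bis(benzyloxy)-6-hydroxybenzoyl]-3-[3,4-bis(benzyloxy)phenyl]prop-2-enoate (E/Z mixture; both isomers converge in step 7)
Conditions: piperidine (10 mol%), AcOH (10 mol%), 4 Å molecular sieves, toluene, rt to 40 °C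
Reagents that add atoms: none
Why: Knoevenagel condensation of the β-keto ester with the aryl aldehyde gives the doubly activated alkene needed for a catalyst-controlled ring closure.

Step 7
Reactants: 10 tert-butyl 2-[2,4-bis(benzyloxy)-6-hydroxybenzoyl]-3-[3,4-bis(benzyloxy)phenyl]prop-2-enoate
Product: 11 tert-butyl (2R,3S)-5,7-bis(benzyloxy)-2-[3,4-bis(benzyloxy)phenyl]-4-oxochromane-3-carboxylate
Conditions: thiourea from 9-amino-9-deoxy-epi-quinidine or 9-amino-9-deoxy-epi-quinine and 3,5-bis(trifluoromethyl)phenyl isothiocyanate (10 mol%, of the pseudoenantiomeric series that gives the 2R chromanone), toluene, −25 °C; cold filtration through a short silica pad, used at once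
Reagents that add atoms: none
Why: Catalytic asymmetric intramolecular oxa-Michael addition (6-endo-trig) to an alkylidene β-keto ester, in which the quinuclidine nitrogen activates the phenol and the thiourea binds the 1,3-dicarbonyl, so the catalyst sets C2 (2R); C3 is a labile β-keto ester centre, drawn as the trans keto form.

Step 8
Reactants: 11 tert-butyl (2R,3S)-5,7-bis(benzyloxy)-2-[3,4-bis(benzyloxy)phenyl]-4-oxochromane-3-carboxylate; 5 [2,4-bis(benzyloxy)-6-(methoxymethoxy)phenyl]lead triacetate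
Product: 12 tert-butyl (2S,3R)-5,7-bis(benzyloxy)-3-[2,4-bis(benzyloxy)-6-(methoxymethoxy)phenyl]-2-[3,4-bis(benzyloxy)phenyl]-4-oxochromane-3-carboxylate (the two aryl groups trans; the C2 descriptor changes by priority only)
Conditions: pyridine (3 equiv), CHCl3, rt to 40 °C
Reagents that add atoms: none
Why: α-Arylation of a β-keto ester by an aryllead triacetate (enol ligand exchange at lead, then reductive ligand coupling), a reaction type used to build hindered aryl-bearing quaternary carbons on 3-alkoxycarbonylchroman-4-ones; the aryl group should enter C3 anti to the C2 aryl group, and the quaternary C3 then blocks any ring opening at C2.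

Step 9
Reactants: 12 tert-butyl (2S,3R)-5,7-bis(benzyloxy)-3-[2,4-bis(benzyloxy)-6-(methoxymethoxy)phenyl]-2-[3,4-bis(benzyloxy)phenyl]-4-oxochromane-3-carboxylate
Product: 14 (2R,3S)-5,7-bis(benzyloxy)-2-[3,4-bis(benzyloxy)phenyl]-3-[2,4-bis(benzyloxy)-6-hydroxyphenyl]chroman-4-one, via keto acid 13 (not isolated)
Conditions: TFA/CH2Cl2 (1:4), H2O (10 equiv), 0 °C to rt
Reagents that add atoms: none
Why: Acidolysis removes the tert-butyl ester and the methoxymethyl acetal, keto acid 13 loses CO2 through its enol, and the new C3–H equilibrates under the acid to the 2,3-trans (3S) arrangement dictated by the C2 aryl group (thermodynamic control).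

Step 10
Reactants: 15 ethyl 3-(4-bromophenyl)-3-oxopropanoate
Product: 16 ethyl (3S)-3-(4-bromophenyl)-3-hydroxypropanoate
Conditions: [RuCl(p-cymene)((R)-BINAP)]Cl (0.5 mol%), H2 (50 bar), EtOH, 60 °C
Reagents that add atoms: none
Why: Noyori asymmetric hydrogenation of a β-keto ester, in which the chiral diphosphine sets the carbinol centre and the aryl bromide is not reduced.

Step 11
Reactants: 16 ethyl (3S)-3-(4-bromophenyl)-3-hydroxypropanoate
Product: 17 ethyl (3S)-3-hydroxy-3-[4-(4,4,5,5-tetramethyl-1,3,2-dioxaborolan-2-yl)phenyl]propanoate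
Conditions: B2pin2, PdCl2(dppf) (3 mol%), KOAc, 1,4-dioxane, 80 °C
Reagents that add atoms: bis(pinacolato)diboron, CC1(C)OB(B2OC(C)(C)C(C)(C)O2)OC1(C)C
Why: Miyaura borylation turns the C–Br bond into a C–B bond, a latent hydroxyl that does not donate electrons to the benzylic carbon; the stereocentre is not involved.

Step 12
Reactants: 17 ethyl (3S)-3-hydroxy-3-[4-(4,4,5,5-tetramethyl-1,3,2-dioxaborolan-2-yl)phenyl]propanoate
Product: 18 (3S)-3-hydroxy-3-[4-(4,4,5,5-tetramethyl-1,3,2-dioxaborolan-2-yl)phenyl]propanoic acid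
Conditions: LiOH, THF/H2O, 0 °C to rt; then 1 M HCl to pH 3
Reagents that add atoms: lithium hydroxide, [Li+].[OH-]
Why: Saponification of the ethyl ester does not touch the carbinol centre, and the pinacol boronate should survive brief cold base.

Step 13
Reactants: 18 (3S)-3-hydroxy-3-[4-(4,4,5,5-tetramethyl-1,3,2-dioxaborolan-2-yl)phenyl]propanoic acid
Product: 20 (4S)-4-[4-(4,4,5,5-tetramethyl-1,3,2-dioxaborolan-2-yl)phenyl]oxetan-2-one, via sulfonic mixed anhydride 19 (not isolated)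
Conditions: PhSO2Cl (2 equiv), pyridine, 0 °C
Reagents that add atoms: none
Why: β-Lactonization by carboxyl activation: the hydroxyl oxygen attacks the acyl carbon of mixed anhydride 19, so the carbinol C–O bond is kept and the configuration is retained.

Step 14
Reactants: 14 (2R,3S)-5,7-bis(benzyloxy)-2-[3,4-bis(benzyloxy)phenyl]-3-[2,4-bis(benzyloxy)-6-hydroxyphenyl]chroman-4-one; 20 (4S)-4-[4-(4,4,5,5-tetramethyl-1,3,2-dioxaborolan-2-yl)phenyl]oxetan-2-one
Product: 23 (2R)-5,7-bis(benzyloxy)-8-[(2R,3S)-5,7-bis(benzyloxy)-2-[3,4-bis(benzyloxy)phenyl]-4-oxochroman-3-yl]-2-[4-(4,4,5,5-tetramethyl-1,3,2-dioxaborolan-2-yl)phenyl]chroman-4-one, via cesium carboxylate 21 (not isolated), via trifluoroacetic mixed anhydride 22 (not isolated)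
Conditions: Cs2CO3 (1.05 equiv), 20 (1.2 equiv), MeCN, 0 °C to rt; then CH2Cl2, TFAA (5 equiv), 0 °C to rt
Reagents that add atoms: none
Why: Proposed new method: the cesium phenoxide of 14 (its only free hydroxyl, on ring D next to the carbon that carries unit 1) attacks the benzylic C4 of the strained (S)-lactone 20 by SN2 alkyl–oxygen fission, which forms the O1–C2 bond of unit 2 with inversion (2R) and gives carboxylate 21, and trifluoroacetic anhydride then converts 21 into mixed anhydride 22, whose acyl carbon attacks C4a, the only free ring-D position ortho to the new ether oxygen, to form the C4–C4a bond. The closest known reaction types are the opening of β-propiolactone and β-butyrolactone by phenoxides at the alkyl carbon and the anhydride- or acid-mediated cyclization of 3-aryloxypropanoic acids to chroman-4-ones; their merger on a 4-aryl lactone to give a flavanone is the new element. Ring F closes as a six-membered ring by intramolecular Friedel–Crafts acylation, which needs no strong Lewis acid because C4a of the phloroglucinol-type ring D has oxygen ortho, ortho and para. The C2 stereocentre of unit 2 is controlled by the lactone alone (stereospecific inversion, independent of unit 1), and boron in place of the para oxygen keeps this benzylic carbon from ionizing (no quinone-methide or SN1 pathway, no decarboxylation of the lactone) until ring F is closed. The step needs O- over C-alkylation and alkyl over acyl attack: a cesium phenoxide in a polar aprotic solvent favours O-attack, acyl attack only gives an aryl ester that can revert through its β-alkoxide, and the linkage through C8 is fixed because 14 has a single phenol. One equivalent of carbonate at 0 °C is chosen so that the C3–H of unit 1 is not enolized.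

Step 15
Reactants: 23 (2R)-5,7-bis(benzyloxy)-8-[(2R,3S)-5,7-bis(benzyloxy)-2-[3,4-bis(benzyloxy)phenyl]-4-oxochroman-3-yl]-2-[4-(4,4,5,5-tetramethyl-1,3,2-dioxaborolan-2-yl)phenyl]chroman-4-one
Product: 25 (2R)-5,7-bis(benzyloxy)-8-[(2R,3S)-5,7-bis(benzyloxy)-2-[3,4-bis(benzyloxy)phenyl]-4-oxochroman-3-yl]-2-(4-hydroxyphenyl)chroman-4-one, via aryl borate 24 (not isolated)
Conditions: Me3NO (3 equiv), CH2Cl2, rt to 40 °C; aqueous work-up
Reagents that add atoms: trimethylamine N-oxide, C[N+](C)(C)[O-]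
Why: ipso-Hydroxylation of the arylboronate (the N-oxide oxygen adds to boron, the aryl group migrates from boron to oxygen, and borate 24 is hydrolysed on work-up) under non-basic, peroxide-free conditions that leave both chromanones and the benzyl ethers alone.

Step 16
Reactants: 25 (2R)-5,7-bis(benzyloxy)-8-[(2R,3S)-5,7-bis(benzyloxy)-2-[3,4-bis(benzyloxy)phenyl]-4-oxochroman-3-yl]-2-(4-hydroxyphenyl)chroman-4-one
Product: 26 (2R)-8-[(2R,3S)-2-(3,4-dihydroxyphenyl)-5,7-dihydroxy-4-oxochroman-3-yl]-5,7-dihydroxy-2-(4-hydroxyphenyl)chroman-4-one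
Conditions: H2 (1 atm), 10% Pd/C, EtOAc/MeOH, rt
Reagents that add atoms: none
Why: Hydrogenolysis of the six benzyl ethers under neutral conditions should free all phenols without touching the three stereocentres.

## Compound list

1 | 3,5-bis(benzyloxy)phenol | Oc1cc(OCc2ccccc2)cc(OCc2ccccc2)c1 | starting material
2 | 1,3-bis(benzyloxy)-5-(methoxymethoxy)benzene | COCOc1cc(OCc2ccccc2)cc(OCc2ccccc2)c1 | intermediate
3 | [2,4-bis(benzyloxy)-6-(methoxymethoxy)phenyl]lithium | [Li]c1c(OCOC)cc(OCc2ccccc2)cc1OCc1ccccc1 | intermediate (not isolated)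
4 | tributyl[2,4-bis(benzyloxy)-6-(methoxymethoxy)phenyl]stannane | CCCC[Sn](CCCC)(CCCC)c1c(OCOC)cc(OCc2ccccc2)cc1OCc1ccccc1 | intermediate
5 | [2,4-bis(benzyloxy)-6-(methoxymethoxy)phenyl]lead triacetate | CC(=O)O[Pb](OC(C)=O)(OC(C)=O)c1c(OCOC)cc(OCc2ccccc2)cc1OCc1ccccc1 | intermediate
6 | 1-(2,4,6-trihydroxyphenyl)ethanone | CC(=O)c1c(O)cc(O)cc1O | starting material
7 | 1-[2,4-bis(benzyloxy)-6-hydroxyphenyl]ethanone | CC(=O)c1c(O)cc(OCc2ccccc2)cc1OCc1ccccc1 | intermediate
8 | tert-butyl 3-[2,4-bis(benzyloxy)-6-hydroxyphenyl]-3-oxopropanoate | CC(C)(C)OC(=O)CC(=O)c1c(O)cc(OCc2ccccc2)cc1OCc1ccccc1 | intermediate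
9 | 3,4-bis(benzyloxy)benzaldehyde | O=Cc1ccc(OCc2ccccc2)c(OCc2ccccc2)c1 | starting material
10 | tert-butyl 2-[2,4-bis(benzyloxy)-6-hydroxybenzoyl]-3-[3,4-bis(benzyloxy)phenyl]prop-2-enoate (E/Z mixture) | CC(C)(C)OC(=O)C(=Cc1ccc(OCc2ccccc2)c(OCc2ccccc2)c1)C(=O)c1c(O)cc(OCc2ccccc2)cc1OCc1ccccc1 | intermediate
11 | tert-butyl (2R,3S)-5,7-bis(benzyloxy)-2-[3,4-bis(benzyloxy)phenyl]-4-oxochromane-3-carboxylate | CC(C)(C)OC(=O)[C@@H]1C(=O)c2c(OCc3ccccc3)cc(OCc3ccccc3)cc2O[C@H]1c1ccc(OCc2ccccc2)c(OCc2ccccc2)c1 | intermediate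
12 | tert-butyl (2S,3R)-5,7-bis(benzyloxy)-3-[2,4-bis(benzyloxy)-6-(methoxymethoxy)phenyl]-2-[3,4-bis(benzyloxy)phenyl]-4-oxochromane-3-carboxylate | COCOc1cc(OCc2ccccc2)cc(OCc2ccccc2)c1[C@]1(C(=O)OC(C)(C)C)C(=O)c2c(OCc3ccccc3)cc(OCc3ccccc3)cc2O[C@H]1c1ccc(OCc2ccccc2)c(OCc2ccccc2)c1 | intermediate
13 | (2S,3R)-5,7-bis(benzyloxy)-3-[2,4-bis(benzyloxy)-6-hydroxyphenyl]-2-[3,4-bis(benzyloxy)phenyl]-4-oxochromane-3-carboxylic acid | Oc1cc(OCc2ccccc2)cc(OCc2ccccc2)c1[C@]1(C(=O)O)C(=O)c2c(OCc3ccccc3)cc(OCc3ccccc3)cc2O[C@H]1c1ccc(OCc2ccccc2)c(OCc2ccccc2)c1 | intermediate (not isolated)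
14 | (2R,3S)-5,7-bis(benzyloxy)-2-[3,4-bis(benzyloxy)phenyl]-3-[2,4-bis(benzyloxy)-6-hydroxyphenyl]chroman-4-one | Oc1cc(OCc2ccccc2)cc(OCc2ccccc2)c1[C@@H]1C(=O)c2c(OCc3ccccc3)cc(OCc3ccccc3)cc2O[C@H]1c1ccc(OCc2ccccc2)c(OCc2ccccc2)c1 | intermediate
15 | ethyl 3-(4-bromophenyl)-3-oxopropanoate | CCOC(=O)CC(=O)c1ccc(Br)cc1 | starting material
16 | ethyl (3S)-3-(4-bromophenyl)-3-hydroxypropanoate | CCOC(=O)C[C@H](O)c1ccc(Br)cc1 | intermediate
17 | ethyl (3S)-3-hydroxy-3-[4-(4,4,5,5-tetramethyl-1,3,2-dioxaborolan-2-yl)phenyl]propanoate | CCOC(=O)C[C@H](O)c1ccc(B2OC(C)(C)C(C)(C)O2)cc1 | intermediate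
18 | (3S)-3-hydroxy-3-[4-(4,4,5,5-tetramethyl-1,3,2-dioxaborolan-2-yl)phenyl]propanoic acid | OC(=O)C[C@H](O)c1ccc(B2OC(C)(C)C(C)(C)O2)cc1 | intermediate
19 | benzenesulfonic (3S)-3-hydroxy-3-[4-(4,4,5,5-tetramethyl-1,3,2-dioxaborolan-2-yl)phenyl]propanoic anhydride | O=C(C[C@H](O)c1ccc(B2OC(C)(C)C(C)(C)O2)cc1)OS(=O)(=O)c1ccccc1 | intermediate (not isolated)
20 | (4S)-4-[4-(4,4,5,5-tetramethyl-1,3,2-dioxaborolan-2-yl)phenyl]oxetan-2-one | O=C1C[C@@H](c2ccc(B3OC(C)(C)C(C)(C)O3)cc2)O1 | intermediate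
21 | cesium (3R)-3-{3,5-bis(benzyloxy)-2-[(2R,3S)-5,7-bis(benzyloxy)-2-[3,4-bis(benzyloxy)phenyl]-4-oxochroman-3-yl]phenoxy}-3-[4-(4,4,5,5-tetramethyl-1,3,2-dioxaborolan-2-yl)phenyl]propanoate | [Cs+].[O-]C(=O)C[C@H](c1ccc(B2OC(C)(C)C(C)(C)O2)cc1)Oc1cc(OCc2ccccc2)cc(OCc2ccccc2)c1[C@@H]1C(=O)c2c(OCc3ccccc3)cc(OCc3ccccc3)cc2O[C@H]1c1ccc(OCc2ccccc2)c(OCc2ccccc2)c1 | intermediate (not isolated)
22 | (3R)-3-{3,5-bis(benzyloxy)-2-[(2R,3S)-5,7-bis(benzyloxy)-2-[3,4-bis(benzyloxy)phenyl]-4-oxochroman-3-yl]phenoxy}-3-[4-(4,4,5,5-tetramethyl-1,3,2-dioxaborolan-2-yl)phenyl]propanoic trifluoroacetic anhydride | FC(F)(F)C(=O)OC(=O)C[C@H](c1ccc(B2OC(C)(C)C(C)(C)O2)cc1)Oc1cc(OCc2ccccc2)cc(OCc2ccccc2)c1[C@@H]1C(=O)c2c(OCc3ccccc3)cc(OCc3ccccc3)cc2O[C@H]1c1ccc(OCc2ccccc2)c(OCc2ccccc2)c1 | intermediate (not isolated)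
23 | (2R)-5,7-bis(benzyloxy)-8-[(2R,3S)-5,7-bis(benzyloxy)-2-[3,4-bis(benzyloxy)phenyl]-4-oxochroman-3-yl]-2-[4-(4,4,5,5-tetramethyl-1,3,2-dioxaborolan-2-yl)phenyl]chroman-4-one | O=C1C[C@H](c2ccc(B3OC(C)(C)C(C)(C)O3)cc2)Oc2c1c(OCc1ccccc1)cc(OCc1ccccc1)c2[C@@H]1C(=O)c2c(OCc3ccccc3)cc(OCc3ccccc3)cc2O[C@H]1c1ccc(OCc2ccccc2)c(OCc2ccccc2)c1 | intermediate
24 | (2R)-5,7-bis(benzyloxy)-8-[(2R,3S)-5,7-bis(benzyloxy)-2-[3,4-bis(benzyloxy)phenyl]-4-oxochroman-3-yl]-2-{4-[(4,4,5,5-tetramethyl-1,3,2-dioxaborolan-2-yl)oxy]phenyl}chroman-4-one | O=C1C[C@H](c2ccc(OB3OC(C)(C)C(C)(C)O3)cc2)Oc2c1c(OCc1ccccc1)cc(OCc1ccccc1)c2[C@@H]1C(=O)c2c(OCc3ccccc3)cc(OCc3ccccc3)cc2O[C@H]1c1ccc(OCc2ccccc2)c(OCc2ccccc2)c1 | intermediate (not isolated)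
25 | (2R)-5,7-bis(benzyloxy)-8-[(2R,3S)-5,7-bis(benzyloxy)-2-[3,4-bis(benzyloxy)phenyl]-4-oxochroman-3-yl]-2-(4-hydroxyphenyl)chroman-4-one | O=C1C[C@H](c2ccc(O)cc2)Oc2c1c(OCc1ccccc1)cc(OCc1ccccc1)c2[C@@H]1C(=O)c2c(OCc3ccccc3)cc(OCc3ccccc3)cc2O[C@H]1c1ccc(OCc2ccccc2)c(OCc2ccccc2)c1 | intermediate
26 | (2R)-8-[(2R,3S)-2-(3,4-dihydroxyphenyl)-5,7-dihydroxy-4-oxochroman-3-yl]-5,7-dihydroxy-2-(4-hydroxyphenyl)chroman-4-one | O=C1C[C@H](c2ccc(O)cc2)Oc2c1c(O)cc(O)c2[C@@H]1C(=O)c2c(O)cc(O)cc2O[C@H]1c1ccc(O)c(O)c1 | target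

## Step count and risks

Total step count: 16. Longest linear sequence: 9 steps (steps 4 to 9, then 14 to 16, starting from 6).

Steps most likely to fail:

1. Step 14 (proposed new method). The hindered phenoxide may attack the lactone slowly, at carbon instead of oxygen, or at the acyl carbon, and the basic stage may enolize C3 of unit 1 and open ring C, which would scramble C2 and C3 of unit 1. The fallback uses known chemistry, sets out from 14 and 17, and returns at 23. The ether bond is made first under neutral conditions by a Mitsunobu reaction of phenol 14 with hydroxy ester 17 (DIAD, PPh3, toluene, 0 °C, inversion at the carbinol), which should give ethyl (3R)-3-{3,5-bis(benzyloxy)-2-[(2R,3S)-5,7-bis(benzyloxy)-2-[3,4-bis(benzyloxy)phenyl]-4-oxochroman-3-yl]phenoxy}-3-[4-(4,4,5,5-tetramethyl-1,3,2-dioxaborolan-2-yl)phenyl]propanoate F1. The ester is then cleaved without base by Me3SnOH (1,2-dichloroethane, 70 °C) to (3R)-3-{3,5-bis(benzyloxy)-2-[(2R,3S)-5,7-bis(benzyloxy)-2-[3,4-bis(benzyloxy)phenyl]-4-oxochroman-3-yl]phenoxy}-3-[4-(4,4,5,5-tetramethyl-1,3,2-dioxaborolan-2-yl)phenyl]propanoic acid F2. TFAA in CH2Cl2 at 0 °C closes ring F through mixed anhydride 22, and the route is rejoined at 23.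

2. Step 8. Ligand coupling at the congested C3 may be slow, so that the β-keto ester loses its C2 configuration by reversible ring opening while it waits, or the lead reagent decomposes first. The fallback sets out from 8 and 5 and returns at 14. The aryl group is introduced before ring C exists: arylation of the acyclic keto ester 8 with 5 (pyridine, CHCl3, 40 °C) should give tert-butyl 3-[2,4-bis(benzyloxy)-6-hydroxyphenyl]-2-[2,4-bis(benzyloxy)-6-(methoxymethoxy)phenyl]-3-oxopropanoate F3. Loss of the ester on silica gel in toluene at reflux gives 1-[2,4-bis(benzyloxy)-6-hydroxyphenyl]-2-[2,4-bis(benzyloxy)-6-(methoxymethoxy)phenyl]ethanone F4. Piperidine-mediated condensation of F4 with aldehyde 9 (EtOH, reflux; aldol condensation, then oxa-Michael closure under thermodynamic 2,3-trans control) gives the racemic flavanone, that is (2R,3S)-5,7-bis(benzyloxy)-2-[3,4-bis(benzyloxy)phenyl]-3-[2,4-bis(benzyloxy)-6-(methoxymethoxy)phenyl]chroman-4-one F5 together with (2S,3R)-5,7-bis(benzyloxy)-2-[3,4-bis(benzyloxy)phenyl]-3-[2,4-bis(benzyloxy)-6-(methoxymethoxy)phenyl]chroman-4-one F6. The two are separated by HPLC on a chiral stationary phase, and HCl in MeOH/THF removes the acetal of F5 to return to 14.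

3. Step 7. Facial selectivity may be poor, because the ortho benzyloxy group twists the aryl ketone and the electron-rich aryl group makes the alkene a weak acceptor, so an uncatalysed closure can compete. The fallback sets out from 7 and returns at 11, and sets C2 by conjugate addition instead. N,N-Dimethylformamide dimethyl acetal (toluene, 90 °C), then HCl, closes 5,7-bis(benzyloxy)-4H-chromen-4-one F7. Asymmetric conjugate addition of [3,4-bis(benzyloxy)phenyl]boronic acid with Pd(OCOCF3)2 and 4-tert-butyl-2-(pyridin-2-yl)-4,5-dihydrooxazole (the ligand antipode that gives the 2R series), NH4PF6 and H2O in 1,2-dichloroethane at 60 °C should give (2R)-5,7-bis(benzyloxy)-2-[3,4-bis(benzyloxy)phenyl]chroman-4-one F8. LiN(SiMe3)2 in THF at −78 °C followed by Boc2O puts the ester on C3 and returns to 11.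

Further compounds

F1 | step 14 | ethyl (3R)-3-{3,5-bis(benzyloxy)-2-[(2R,3S)-5,7-bis(benzyloxy)-2-[3,4-bis(benzyloxy)phenyl]-4-oxochroman-3-yl]phenoxy}-3-[4-(4,4,5,5-tetramethyl-1,3,2-dioxaborolan-2-yl)phenyl]propanoate | CCOC(=O)C[C@H](c1ccc(B2OC(C)(C)C(C)(C)O2)cc1)Oc1cc(OCc2ccccc2)cc(OCc2ccccc2)c1[C@@H]1C(=O)c2c(OCc3ccccc3)cc(OCc3ccccc3)cc2O[C@H]1c1ccc(OCc2ccccc2)c(OCc2ccccc2)c1
F2 | step 14 | (3R)-3-{3,5-bis(benzyloxy)-2-[(2R,3S)-5,7-bis(benzyloxy)-2-[3,4-bis(benzyloxy)phenyl]-4-oxochroman-3-yl]phenoxy}-3-[4-(4,4,5,5-tetramethyl-1,3,2-dioxaborolan-2-yl)phenyl]propanoic acid | OC(=O)C[C@H](c1ccc(B2OC(C)(C)C(C)(C)O2)cc1)Oc1cc(OCc2ccccc2)cc(OCc2ccccc2)c1[C@@H]1C(=O)c2c(OCc3ccccc3)cc(OCc3ccccc3)cc2O[C@H]1c1ccc(OCc2ccccc2)c(OCc2ccccc2)c1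
F3 | step 8 | tert-butyl 3-[2,4-bis(benzyloxy)-6-hydroxyphenyl]-2-[2,4-bis(benzyloxy)-6-(methoxymethoxy)phenyl]-3-oxopropanoate | COCOc1cc(OCc2ccccc2)cc(OCc2ccccc2)c1C(C(=O)OC(C)(C)C)C(=O)c1c(O)cc(OCc2ccccc2)cc1OCc1ccccc1
F4 | step 8 | 1-[2,4-bis(benzyloxy)-6-hydroxyphenyl]-2-[2,4-bis(benzyloxy)-6-(methoxymethoxy)phenyl]ethanone | COCOc1cc(OCc2ccccc2)cc(OCc2ccccc2)c1CC(=O)c1c(O)cc(OCc2ccccc2)cc1OCc1ccccc1
F5 | step 8 | (2R,3S)-5,7-bis(benzyloxy)-2-[3,4-bis(benzyloxy)phenyl]-3-[2,4-bis(benzyloxy)-6-(methoxymethoxy)phenyl]chroman-4-one | COCOc1cc(OCc2ccccc2)cc(OCc2ccccc2)c1[C@@H]1C(=O)c2c(OCc3ccccc3)cc(OCc3ccccc3)cc2O[C@H]1c1ccc(OCc2ccccc2)c(OCc2ccccc2)c1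
F6 | step 8 | (2S,3R)-5,7-bis(benzyloxy)-2-[3,4-bis(benzyloxy)phenyl]-3-[2,4-bis(benzyloxy)-6-(methoxymethoxy)phenyl]chroman-4-one | COCOc1cc(OCc2ccccc2)cc(OCc2ccccc2)c1[C@H]1C(=O)c2c(OCc3ccccc3)cc(OCc3ccccc3)cc2O[C@@H]1c1ccc(OCc2ccccc2)c(OCc2ccccc2)c1
F7 | step 7 | 5,7-bis(benzyloxy)-4H-chromen-4-one | O=c1ccoc2cc(OCc3ccccc3)cc(OCc3ccccc3)c12
F8 | step 7 | (2R)-5,7-bis(benzyloxy)-2-[3,4-bis(benzyloxy)phenyl]chroman-4-one | O=C1C[C@H](c2ccc(OCc3ccccc3)c(OCc3ccccc3)c2)Oc2cc(OCc3ccccc3)cc(OCc3ccccc3)c21
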